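**Retrosynthetic overview**

1. The target is the bis-O-methyl ether of hinnuliquinone, so the last disconnection is a double O-methylation of the two vinylogous-acid OH groups.
2. The quinone ring is the only ring built (both indoles are bought). It is disconnected into two molecules of a 2-tert-prenylated indol-3-ylpyruvate methyl ester, joined head-to-tail by an intermolecular Claisen and then a Dieckmann condensation, as in the enzymatic dimerisation of indolepyruvate. The cyclohexanetetraone formed is already the dihydroxyquinone tautomer, so no oxidant is needed.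
3. The α-keto ester comes from an α-azido ester (base-induced loss of N2, then hydrolysis), which comes from tryptophan methyl ester by diazo transfer. This is a chemical stand-in for the transamination of tryptophan.
4. The C2 tert-prenyl group is installed on the azido ester by chloroindolenine/prenylborane reverse prenylation. It is placed before quinone formation because an allylborane would attack a quinone.
5. Forward order: indole rings from L-tryptophan methyl ester → C2 prenylation → keto ester → quinone ring → O-methylation.

Assumption: the target has no stereocentre (rotamers about the two indole–quinone bonds are unspecified and equilibrate), so it is made as the single achiral compound drawn; the S centre carried from L-tryptophan is erased in step 3.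

**Route**

Step 1
Reactants: 1 L-tryptophan methyl ester hydrochloride
Product: 2 methyl (2S)-2-azido-3-(1H-indol-3-yl)propanoate
Conditions: imidazole-1-sulfonyl azide hydrogen sulfate (1.2 equiv), K2CO3 (3 equiv), CuSO4·5H2O (1 mol %), MeOH, rt
Reagents that add atoms: imidazole-1-sulfonyl azide hydrogen sulfate, [N-]=[N+]=NS(=O)(=O)n1ccnc1.OS(=O)(=O)O
Why: Copper-catalysed diazo transfer turns the primary amine into an azide with retention at Cα (S), giving a nitrogen group that has no N–H to be chlorinated in step 2 and is a latent imine for step 3.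

Step 2
Reactants: 2 methyl (2S)-2-azido-3-(1H-indol-3-yl)propanoate
Product: 4 methyl (2S)-2-azido-3-[2-(2-methylbut-3-en-2-yl)-1H-indol-3-yl]propanoate, via 3-chloroindolenine 3 (not isolated)
Conditions: tBuOCl (1.05 equiv), Et3N (1.2 equiv), THF, −78 °C; then B-prenyl-9-BBN (2 equiv, made in a second flask from 9-BBN-H and 3-methylbuta-1,2-diene, THF, rt), −78 °C → rt; H2O
Reagents that add atoms: B-prenyl-9-BBN, CC(C)=CCB1C2CCCC1CCC2 (its C5 unit comes from 3-methylbuta-1,2-diene, CC(C)=C=C); tert-butyl hypochlorite, CC(C)(C)OCl (its Cl stays only in 3)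
Why: Danishefsky-type reverse prenylation: C3 chlorination gives the chloroindolenine, its C=N is allylborated at C2 through a six-membered transition state with allylic transposition (hence the 1,1-dimethylallyl group), and loss of HCl restores the indole; Cα is untouched, and the azide and methyl ester should be inert to the allylborane at low temperature.

Step 3
Reactants: 4 methyl (2S)-2-azido-3-[2-(2-methylbut-3-en-2-yl)-1H-indol-3-yl]propanoate
Product: 6 methyl 3-[2-(2-methylbut-3-en-2-yl)-1H-indol-3-yl]-2-oxopropanoate, via α-imino ester 5 (not isolated)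
Conditions: LiOMe (0.2 equiv), THF/MeOH, 0 °C → rt (N2 evolution); then 1 M HCl, rt
Reagents that add atoms: water, O
Why: Alkoxide-catalysed deprotonation at the carbon bearing azide and ester expels N2 (base-induced α-azido ester to α-imino ester conversion, a formal transamination), and the imine/enamine is hydrolysed by dilute acid to the α-keto ester only after the base is quenched, so the keto ester never meets base; the Cα stereocentre is destroyed here.

Step 4
Reactants: 6 methyl 3-[2-(2-methylbut-3-en-2-yl)-1H-indol-3-yl]-2-oxopropanoate (two molecules)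
Product: 8 hinnuliquinone = 2,5-dihydroxy-3,6-bis[2-(2-methylbut-3-en-2-yl)-1H-indol-3-yl]-1,4-benzoquinone, via open-chain triketo ester 7 (not isolated)
Conditions: NaH (1.2 equiv), degassed THF (0.5 M), 0 °C → 65 °C, Ar; then 1 M HCl
Reagents that add atoms: none
Why: Proposed new method: full conversion of 6 into its sodium enolate removes every free ketone, so the aldol/isotetronate dimerisation seen with catalytic base has no acceptor; the enolate carbon of one molecule then attacks the ester carbonyl of another (Claisen, loss of methoxide) to give 7, which closes by a six-membered Dieckmann condensation, any O-acylated species revert through methoxide, and the doubly vinylogous carboxylate dianion of 8 is the thermodynamic sink, the cyclohexane-1,2,4,5-tetraone being a tautomer of the dihydroxyquinone so that no oxidant is needed; the closest known reaction type is the classical alkoxide-mediated self-condensation of α-keto esters RCH2COCO2R′ to 2,5-dialkyl-3,6-dihydroxybenzoquinones, and the enzymatic thioester Claisen/Dieckmann dimerisation of indolepyruvate.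

Step 5
Reactants: 8 hinnuliquinone
Product: 9 2,5-dimethoxy-3,6-bis[2-(2-methylbut-3-en-2-yl)-1H-indol-3-yl]-1,4-benzoquinone (target)
Conditions: TMSCHN2 (3 equiv), CH2Cl2/MeOH 4:1, 0 °C → rt
Reagents that add atoms: (trimethylsilyl)diazomethane, C[Si](C)(C)C=[N+]=[N-]
Why: Diazoalkane esterification: the two enolic OH groups are vinylogous carboxylic acids (pKa about 3–5) and are O-methylated, whereas the indole N–H (pKa about 17–21), the tetrasubstituted quinone double bonds and the terminal alkenes do not react.

**Compound list**

1 | L-tryptophan methyl ester hydrochloride (S) | COC(=O)[C@@H](N)Cc1c[nH]c2ccccc12.Cl | starting material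
2 | methyl (2S)-2-azido-3-(1H-indol-3-yl)propanoate | COC(=O)[C@@H](N=[N+]=[N-])Cc1c[nH]c2ccccc12 | intermediate
3 | methyl (2S)-2-azido-3-(3-chloro-3H-indol-3-yl)propanoate (3-chloroindolenine, both C3 epimers; not isolated) | COC(=O)[C@@H](N=[N+]=[N-])CC1(Cl)C=Nc2ccccc12 | intermediate
4 | methyl (2S)-2-azido-3-[2-(2-methylbut-3-en-2-yl)-1H-indol-3-yl]propanoate | COC(=O)[C@@H](N=[N+]=[N-])Cc1c(C(C)(C)C=C)[nH]c2ccccc12 | intermediate
5 | methyl 2-imino-3-[2-(2-methylbut-3-en-2-yl)-1H-indol-3-yl]propanoate (in equilibrium with its enamine tautomer; not isolated) | COC(=O)C(=N)Cc1c(C(C)(C)C=C)[nH]c2ccccc12 | intermediate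
6 | methyl 3-[2-(2-methylbut-3-en-2-yl)-1H-indol-3-yl]-2-oxopropanoate (keto/enol mixture) | COC(=O)C(=O)Cc1c(C(C)(C)C=C)[nH]c2ccccc12 | intermediate
7 | methyl 3,6-bis[2-(2-methylbut-3-en-2-yl)-1H-indol-3-yl]-2,4,5-trioxohexanoate (racemic at C3, present as its sodium enolate; not isolated) | COC(=O)C(=O)C(c1c(C(C)(C)C=C)[nH]c2ccccc12)C(=O)C(=O)Cc1c(C(C)(C)C=C)[nH]c2ccccc12 | intermediate
8 | hinnuliquinone, 2,5-dihydroxy-3,6-bis[2-(2-methylbut-3-en-2-yl)-1H-indol-3-yl]cyclohexa-2,5-diene-1,4-dione | C=CC(C)(C)c1[nH]c2ccccc2c1C1=C(O)C(=O)C(c2c(C(C)(C)C=C)[nH]c3ccccc23)=C(O)C1=O | intermediate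
9 | 2,5-dimethoxy-3,6-bis[2-(2-methylbut-3-en-2-yl)-1H-indol-3-yl]cyclohexa-2,5-diene-1,4-dione (CNP0331285.0) | C=CC(C)(C)c1[nH]c2ccccc2c1C1=C(OC)C(=O)C(c2c(C(C)(C)C=C)[nH]c3ccccc23)=C(OC)C1=O | target

**Step count and risks**

Total step count: 5. Longest linear sequence: 5 steps (1 → 2 → 4 → 6 → 8 → 9); the prenylborane is a reagent made in situ and is not counted.

The three steps most likely to fail are steps 4, 2 and 3, in that order of risk.

Step 2 (reverse prenylation in the presence of the azide; this combination is untested). The fallback sets out from 1 and comes back at 4, installing the azide only after the prenylation. 1 is condensed with phthalic anhydride (Et3N, toluene, reflux, Dean–Stark) to give N-phthaloyl-L-tryptophan methyl ester F1. F1 is put through the same tBuOCl/Et3N then B-prenyl-9-BBN sequence, for which a phthalimide-protected tryptophan ester is an established substrate, to give methyl (2S)-2-phthalimido-3-[2-(2-methylbut-3-en-2-yl)-1H-indol-3-yl]propanoate F2. Hydrazinolysis (N2H4·H2O, EtOH, rt) frees methyl (2S)-2-amino-3-[2-(2-methylbut-3-en-2-yl)-1H-indol-3-yl]propanoate F3. Diazo transfer under the conditions of step 1 then gives 4.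

Step 3 (loss of N2 may be followed by self-condensation of the enamine to a dehydro-diketopiperazine, or the hydrolysis may be sluggish). The fallback sets out from 4 and comes back at 6, replacing the azide elimination by a pyridoxal-type transamination. Staudinger reduction of 4 (PPh3, THF/H2O) gives the amine F3 of the previous fallback. Condensation with 4-formyl-1-methylpyridinium benzenesulfonate (CH2Cl2/DMF, rt) gives the aldimine methyl (2S)-2-[(E)-(1-methylpyridinium-4-yl)methylideneamino]-3-[2-(2-methylbut-3-en-2-yl)-1H-indol-3-yl]propanoate benzenesulfonate F4. DBU induces the 1,3-prototropic shift to the ketimine methyl 2-[(1-methylpyridinium-4-yl)methylimino]-3-[2-(2-methylbut-3-en-2-yl)-1H-indol-3-yl]propanoate benzenesulfonate F5. Aqueous oxalic acid hydrolyses F5 to 6.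

Step 4 (the aldol/isotetronate dimer, O-acylation or steric hindrance next to the tert-prenyl group may defeat the double Claisen). The fallback sets out from 6 and comes back at 8, changing the acyl donor to a thioester as the enzyme does. Saponification of 6 (LiOH, THF/H2O, 0 °C) gives 3-[2-(2-methylbut-3-en-2-yl)-1H-indol-3-yl]-2-oxopropanoic acid F6. Coupling with N-acetylcysteamine (EDC·HCl, CH2Cl2, 0 °C) gives the thioester S-(2-acetamidoethyl) 3-[2-(2-methylbut-3-en-2-yl)-1H-indol-3-yl]-2-oxopropanethioate F7. Soft enolisation (MgBr2·OEt2, iPr2NEt, CH2Cl2, rt) then drives the chelation-organised thio-Claisen/Dieckmann sequence, with thiolate as the better leaving group and no strong base, to give 8.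

**Further compounds**

F1 | step 2 | N-phthaloyl-L-tryptophan methyl ester | COC(=O)[C@@H](N1C(=O)c2ccccc2C1=O)Cc1c[nH]c2ccccc12
F2 | step 2 | methyl (2S)-2-phthalimido-3-[2-(2-methylbut-3-en-2-yl)-1H-indol-3-yl]propanoate | COC(=O)[C@@H](N1C(=O)c2ccccc2C1=O)Cc1c(C(C)(C)C=C)[nH]c2ccccc12
F3 | step 2 | methyl (2S)-2-amino-3-[2-(2-methylbut-3-en-2-yl)-1H-indol-3-yl]propanoate | COC(=O)[C@@H](N)Cc1c(C(C)(C)C=C)[nH]c2ccccc12
F4 | step 3 | methyl (2S)-2-[(E)-(1-methylpyridinium-4-yl)methylideneamino]-3-[2-(2-methylbut-3-en-2-yl)-1H-indol-3-yl]propanoate benzenesulfonate | COC(=O)[C@@H](/N=C/c1cc[n+](C)cc1)Cc1c(C(C)(C)C=C)[nH]c2ccccc12.[O-]S(=O)(=O)c1ccccc1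
F5 | step 3 | methyl 2-[(1-methylpyridinium-4-yl)methylimino]-3-[2-(2-methylbut-3-en-2-yl)-1H-indol-3-yl]propanoate benzenesulfonate | COC(=O)C(Cc1c(C(C)(C)C=C)[nH]c2ccccc12)=NCc1cc[n+](C)cc1.[O-]S(=O)(=O)c1ccccc1
F6 | step 4 | 3-[2-(2-methylbut-3-en-2-yl)-1H-indol-3-yl]-2-oxopropanoic acid | OC(=O)C(=O)Cc1c(C(C)(C)C=C)[nH]c2ccccc12
F7 | step 4 | S-(2-acetamidoethyl) 3-[2-(2-methylbut-3-en-2-yl)-1H-indol-3-yl]-2-oxopropanethioate | CC(=O)NCCSC(=O)C(=O)Cc1c(C(C)(C)C=C)[nH]c2ccccc12
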